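## The problem

AKML B (41) is a 24-membered macrolactone (C1–C23 plus the ring oxygen) with one methyl branch (C24) and a cis-oxirane at C6–C7 fused to the large ring. The chain is unbranched: a long methylene run (C10–C17) separates the Z-olefin C18=C19 and the C23 carbinol from the dense C1–C9 region, which holds the Z-enoate, the C5 carbinol, the oxirane and the C8/C9 diol. Of the six stereocentres, C23 is too remote to be controlled by anything and has to be bought. C9 can control C8 by chelation if C8 is made from an aldehyde. A free C8 hydroxyl can then deliver oxygen to C6/C7 of a cis-olefin, since the oxirane is threo to O8 and erythro to O5. C5 is insulated from C8 by two carbons and needs a reagent-controlled step. The Z-enoate isomerises and accepts nucleophiles, a C3 aldehyde β to the C5 oxygen can eliminate, the epoxy triol is open to acid and to Payne migration, and the isolated C18=C19 olefin rules out peracids, unselective hydrogenation and metathesis. The enabling feature is that the oxirane carbons C6 and C7 lie between two carbinol carbons, C5 and C8. This is a but-2-yne-1,4-diol pattern, so C5–C8 can be made from acetylene and two carbonyl partners, and if C5 arrives as a ketone and C8 as an alcohol the two oxygens are differentiated from the start.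

## Retrosynthesis

**Ring opening at C2=C3.** After removal of the O5/O8 silyl groups and the O9 p-methoxybenzyl (PMB) group (41 ⇐ 40 ⇐ 39), macrolactone 39 is cut at the C2=C3 double bond to give aldehyde 38, which carries a bis(2,2,2-trifluoroethyl)phosphonoacetate on O23. The neighbouring cut, the C1–O23 ester bond, would require activating a Z-enoic acid, which isomerises under acyl-transfer catalysis. Cutting the olefin makes the ester by a simple acylation and sets the Z geometry in the ring-closing event. The precursor is acyclic; the forward reaction has to be Z-selective under base mild enough for a β-silyloxy aldehyde.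

**Unveiling order at the two chain ends.** 38 comes from alcohol 37 and this from 36, the ester of C23 alcohol 34 with acid 35; 34 comes from the fully protected epoxide 33, the O8 silyl ether of 32. Only the C1–O23 bond is cut here. Because O23 has to be freed before O3, the groups are chosen in a lability series: secondary triethylsilyl (TES) on O23, primary tert-butyldimethylsilyl (TBS) on O3, hindered secondary TBS on O5 and O8, PMB on O9. The forward steps must be three selective deprotections.

**Oxirane.** 32 is cut at both C–O bonds of the oxirane to give Z-allylic alcohol 31. Making the oxirane by displacement would need two more differentiated oxygens; oxygen transfer needs only the O8 hydroxyl already present. The precursor has two stereocentres fewer. The forward step must deliver oxygen syn to O8 and leave C18=C19 untouched.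

**Olefin and C5 carbinol.** 31 comes from alkyne 30 by semihydrogenation, and 30 from hydroxy ynone 26 through 29, 28 and 27. The C5–H bond is cut (ketone 27), and O8 is freed by removing a temporary acetate. The alkyne guarantees the cis geometry, and the ketone lets a catalyst set C5 while the acetate keeps O5 and O8 apart. The forward reduction must override the distant C8/C9 centres.

**Acetylene linchpin (key cut).** 26 is cut at C7–C8 and C5–C6 into aldehyde 18, ethynylmagnesium bromide 22 and Weinreb amide 21. Cutting only one of these bonds would need a preformed chiral alkynol or ynone; cutting both uses a two-carbon reagent of no value and joins the two branches in one flask. The precursors hold C3–C5 and C8–C24 with only C9 and C23 as stereocentres. The forward reaction must be syn-selective at C8 and acylate only once.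

**C8 aldehyde.** 18 comes from alcohol 17, this from acetal 16 by reductive opening, and 16 from alcohol 15 by oxidative PMB transfer. 15 is cut at C10–C11 into glycidyl ether 13 (from (S)-glycidol 12) and Grignard reagent 14. The PMB group thus protects O8 during the epoxide opening and ends on O9, where the key step needs it. The forward opening must be regioselective at the terminal carbon.

**C11–C24 chain.** 14 comes from bromide 11 and alcohol 10. 10 is cut at C18=C19 into ylide 9 (from salt 8, from 8-bromooctan-1-ol 7) and aldehyde 6. 6 comes via ozonide 5 from alkene 4, the silyl ether of 3, made from (R)-propylene oxide 1 and but-3-enylmagnesium bromide 2 (C21–C22 cut). A Wittig cut here puts the Z-olefin in early, from cheap pieces. The forward step needs kinetic Z-selectivity.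

**Amide.** 21 comes from ester 20 and methyl 3-hydroxypropanoate 19; the forward steps are silylation and aminolysis.

## Roads not taken

**Alternative 1:** Z-selective phosphonate olefination as the strategic step. The cut is C2=C3. The seco aldehyde A1 is closed with K2CO3/18-crown-6 to the tris(triethylsilyl) macrolide A2.
- Merits: the fragile Z-enoate is made last, no Z-enoic acid is ever activated, and A2 loses three TES groups in one very mild step.
- Weak points: as a strategy it does not say how the C5–C8 array is built, and it needs a protecting-group exchange to bring TES onto O5, O8 and O9.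
- Comparison: this ring closure is as good as any available, and the chosen plan uses the same reaction at step 26. Alternative 1 is better in its final deprotection (one step, TES) than the chosen plan (two steps, hindered TBS plus PMB). Against this the chosen plan sets a protecting-group array that needs no exchange: PMB is the chelating group of the key step, and TBS is what allows O23 to be freed first.

**Alternative 2:** late oxygen transfer to the macrocyclic olefin. The cut is the two oxirane C–O bonds on the ring. The macrocyclic allylic alcohol A3 is treated with VO(acac)2/t-BuOOH to give epoxide A4.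
- Merits: the oxirane, the most fragile function, is spared about eight steps, including fluoride, DDQ and the basic ring closure.
- Weak points: face selectivity then depends on the conformation of a 24-membered ring instead of the well-understood acyclic allylic-strain model. The free O8 hydroxyl also has to be masked during the C3 oxidation and unmasked again on the macrocycle, so no step is saved.
- Comparison: Alternative 2 is better at protecting the oxirane from late reagents. The chosen plan sets against it a predictable, matched acyclic epoxidation whose outcome is known before the macrocyclisation is committed.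

**Alternative 3:** silicon-tethered ring-closing metathesis. The cut is C6=C7. The bis-allyl diisopropylsilyl ether A5 is closed with the first-generation Grubbs catalyst RuCl2(PCy3)2(=CHPh) to the seven-membered silaketal A6.
- Merits: the cis geometry is enforced by the small ring without semihydrogenation, and C5 and C8 come from two independent vinyl carbinols.
- Weak points: the C18=C19 olefin is exposed to a metathesis catalyst. The unsymmetrical silaketal needs two sequential silylations. Each of C5 and C8 needs its own asymmetric step. Removing the tether frees O5 and O8 together, which brings back the differentiation problem before the directed epoxidation.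
- Comparison: Alternative 3 is better in geometric certainty and modularity. The chosen plan sets against it two C–C bonds and one stereocentre in a single flask, O5 and O8 differentiated from the start (ketone and alcohol), and no metathesis catalyst near C18=C19.

Key step: step 14

Assumption: atoms are numbered as in the target (C1 lactone carbonyl, C23 lactone carbinol, C24 methyl), and but-3-enylmagnesium bromide, ethynylmagnesium bromide and bis(2,2,2-trifluoroethyl)phosphonoacetic acid are taken as purchasable reagents.

## Steps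

Step 1
Reactants: 1 (R)-propylene oxide; 2 but-3-enylmagnesium bromide
Product: 3 (R)-hept-6-en-2-ol
Conditions: CuI (10 mol%), THF, −30 → 0 °C; aq NH4Cl
Reagents that add atoms: none
Why: Copper-catalysed Grignard opening of a terminal epoxide goes by SN2 at the unsubstituted carbon, so the C23 centre of 1 is carried over unchanged.

Step 2
Reactants: 3 (R)-hept-6-en-2-ol
Product: 4 (R)-triethyl(hept-6-en-2-yloxy)silane
Conditions: Et3SiCl, imidazole, CH2Cl2, 0 °C → rt
Reagents that add atoms: chlorotriethylsilane, CC[Si](Cl)(CC)CC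
Why: Standard silylation of a secondary alcohol; TES is chosen so that O23 can later be freed before any TBS ether.

Step 3
Reactants: 4 (R)-triethyl(hept-6-en-2-yloxy)silane
Product: 6 (R)-5-(triethylsilyloxy)hexanal, via ozonide 5 (not isolated)
Conditions: O3, CH2Cl2, −78 °C; PPh3, −78 °C → rt
Reagents that add atoms: ozone, [O-][O+]=O
Why: Ozonolysis of a terminal olefin with reductive work-up gives the aldehyde and formaldehyde; the silyl ether and the stereocentre are not involved.

Step 4
Reactants: 7 8-bromooctan-1-ol
Product: 8 (8-hydroxyoctyl)triphenylphosphonium bromide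
Conditions: PPh3, MeCN, reflux
Reagents that add atoms: triphenylphosphine, c1ccc(cc1)P(c1ccccc1)c1ccccc1
Why: SN2 quaternisation of a primary bromide; the free hydroxyl does not interfere.

Step 5
Reactants: 8 (8-hydroxyoctyl)triphenylphosphonium bromide; 6 (R)-5-(triethylsilyloxy)hexanal
Product: 10 (8Z,13R)-13-(triethylsilyloxy)tetradec-8-en-1-ol, via alkoxide ylide 9 (not isolated)
Conditions: 8, NaN(SiMe3)2 (2 equiv), THF, 0 °C; then 6, −78 °C → rt
Reagents that add atoms: none
Why: Wittig reaction of a non-stabilised ylide under lithium-free conditions at low temperature is kinetically Z-selective and sets the C18=C19 geometry; the second equivalent of base only forms the alkoxide.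

Step 6
Reactants: 10 (8Z,13R)-13-(triethylsilyloxy)tetradec-8-en-1-ol
Product: 11 (2R,6Z)-14-bromo-2-(triethylsilyloxy)tetradec-6-ene
Conditions: CBr4, PPh3, imidazole, CH2Cl2, 0 °C
Reagents that add atoms: carbon tetrabromide, BrC(Br)(Br)Br
Why: Appel bromination of a primary alcohol under buffered, neutral conditions that a secondary TES ether and a Z-olefin tolerate.

Step 7
Reactants: 12 (S)-glycidol
Product: 13 (R)-2-[(4-methoxybenzyloxy)methyl]oxirane
Conditions: NaH, 4-methoxybenzyl chloride, n-Bu4NI (cat.), THF/DMF, 0 °C → rt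
Reagents that add atoms: 4-methoxybenzyl chloride, COc1ccc(CCl)cc1
Why: Williamson etherification; the Payne equilibrium of glycidol alkoxide is degenerate and returns the same enantiomer, so the centre is preserved (the descriptor changes from S to R only because the CIP priorities change).

Step 8
Reactants: 11 (2R,6Z)-14-bromo-2-(triethylsilyloxy)tetradec-6-ene; 13 (R)-2-[(4-methoxybenzyloxy)methyl]oxirane
Product: 15 (2R,11Z,16R)-1-(4-methoxybenzyloxy)-16-(triethylsilyloxy)heptadec-11-en-2-ol, via Grignard reagent 14 (not isolated)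
Conditions: Mg, THF, rt → 40 °C; then CuI (10 mol%), 13, THF, −30 → 0 °C
Reagents that add atoms: none
Why: Copper-catalysed Grignard opening at the terminal epoxide carbon forms C10–C11 and leaves the glycidol centre (C9) untouched.

Step 9
Reactants: 15 (2R,11Z,16R)-1-(4-methoxybenzyloxy)-16-(triethylsilyloxy)heptadec-11-en-2-ol
Product: 16 (4R)-2-(4-methoxyphenyl)-4-[(9Z,14R)-14-(triethylsilyloxy)pentadec-9-enyl]-1,3-dioxolane (both acetal epimers)
Conditions: DDQ (1.2 equiv), 4 Å molecular sieves, CH2Cl2, 0 °C
Reagents that add atoms: none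
Why: Anhydrous DDQ oxidation of a PMB ether gives a benzylic oxocarbenium ion that is trapped by the neighbouring C9 hydroxyl as the p-methoxybenzylidene acetal; the acetal epimers converge in the next step.

Step 10
Reactants: 16 the p-methoxybenzylidene acetal
Product: 17 (2R,11Z,16R)-2-(4-methoxybenzyloxy)-16-(triethylsilyloxy)heptadec-11-en-1-ol
Conditions: iBu2AlH, CH2Cl2, −78 → 0 °C; aq potassium sodium tartrate
Reagents that add atoms: none
Why: Regioselective reductive acetal opening: the aluminium reagent binds the less hindered primary oxygen (O8), that C–O bond breaks, and hydride reduces the oxocarbenium ion, leaving PMB on O9 and a free primary alcohol.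

Step 11
Reactants: 17 (2R,11Z,16R)-2-(4-methoxybenzyloxy)-16-(triethylsilyloxy)heptadec-11-en-1-ol
Product: 18 (2R,11Z,16R)-2-(4-methoxybenzyloxy)-16-(triethylsilyloxy)heptadec-11-enal (C8–C24 aldehyde)
Conditions: Dess–Martin periodinane, NaHCO3, CH2Cl2, 0 °C → rt; used crude
Reagents that add atoms: none
Why: Buffered Dess–Martin oxidation gives the α-alkoxy aldehyde without base strong enough to epimerise C9.

Step 12
Reactants: 19 methyl 3-hydroxypropanoate
Product: 20 methyl 3-(tert-butyldimethylsilyloxy)propanoate
Conditions: t-BuMe2SiCl, imidazole, DMF, rt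
Reagents that add atoms: tert-butyldimethylsilyl chloride, CC(C)(C)[Si](C)(C)Cl
Why: Standard silylation of a primary alcohol.

Step 13
Reactants: 20 methyl 3-(tert-butyldimethylsilyloxy)propanoate
Product: 21 3-(tert-butyldimethylsilyloxy)-N-methoxy-N-methylpropanamide
Conditions: MeNH(OMe)·HCl, iPrMgCl, THF, −20 → 0 °C
Reagents that add atoms: N,O-dimethylhydroxylamine hydrochloride, CNOC.Cl
Why: Direct conversion of an ester into the Weinreb amide by the chloromagnesium amide; the low temperature avoids β-elimination of the silyloxy group.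

Step 14
Reactants: 18 C8–C24 aldehyde; 22 ethynylmagnesium bromide; 21 3-(tert-butyldimethylsilyloxy)-N-methoxy-N-methylpropanamide
Product: 26 C3–C24 hydroxy ynone (8R,9R,18Z,23R; 3-OTBS; 5-oxo; 6-yne; 8-OH; 9-OPMB; 23-OTES), via bromomagnesium alkoxide 23 (not isolated), via dimagnesium alkoxide acetylide 24 (not isolated), via magnesium hemiaminal adduct 25 (not isolated)
Conditions: 18, MgBr2·OEt2 (2 equiv), CH2Cl2, −78 °C; 22 (THF solution), −78 → −20 °C; EtMgBr, THF, 0 °C → rt; 21 (excess), 0 °C → rt; inverse quench into cold aq NaHSO4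
Reagents that add atoms: none
Why: MgBr2 ties the aldehyde oxygen and the O9 ether oxygen into a five-membered chelate (Cram chelate model), and the small ethynyl nucleophile attacks C8 from the face away from the C10 chain, giving alkoxide 23 with the 8,9-syn relationship. EtMgBr then removes the acetylenic proton of 23 to give the C,O-dimagnesium species 24, whose carbon terminus adds to amide 21. The resulting N-methoxy-N-methyl hemiaminal magnesium chelate 25 survives until the quench, so only one acyl transfer takes place. The closest known reactions are chelation-controlled alkynyl Grignard additions to α-alkoxy aldehydes and the acylation of metalated propargylic alkoxides by Weinreb amides; the two are only run in sequence in one flask here. Two skeletal bonds (C7–C8, C5–C6) form and no ring closes. The one new stereocentre, C8, is controlled by C9 through the chelate, which is why O9 carries PMB and not a silyl group and why CH2Cl2 is the bulk solvent. The step needs syn face selectivity, C-acylation in preference to O-acylation (the magnesium alkoxide does not react with a Weinreb amide) and mono-addition. The acidic inverse quench protonates the released N,O-dimethylhydroxylamine so that it cannot add to the ynone.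

Step 15
Reactants: 26 C3–C24 hydroxy ynone
Product: 27 O8 acetate of 26 (8R,9R,18Z,23R)
Conditions: Ac2O, pyridine, DMAP (cat.), CH2Cl2, 0 °C
Reagents that add atoms: acetic anhydride, CC(=O)OC(C)=O
Why: Acetylation of the only free hydroxyl; the acetate marks O8 so that O5, once formed, can be protected separately.

Step 16
Reactants: 27 O8 acetate of the ynone
Product: 28 C5 propargylic alcohol (5S,8R,9R,18Z,23R; 8-OAc)
Conditions: Ru[(S,S)-TsNCHPhCHPhNH](p-cymene) (5 mol%), iPrOH, rt
Reagents that add atoms: none
Why: Noyori asymmetric transfer hydrogenation of an alkynyl ketone under base-free conditions; the alkyne takes the place of the aryl group in the transition state, so the (S,S) catalyst is expected to give the 5S carbinol under catalyst control.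

Step 17
Reactants: 28 C5 propargylic alcohol
Product: 29 O5 tert-butyldimethylsilyl ether (5S,8R,9R,18Z,23R; 8-OAc)
Conditions: t-BuMe2SiOTf, 2,6-lutidine, CH2Cl2, −78 °C
Reagents that add atoms: tert-butyldimethylsilyl trifluoromethanesulfonate, CC(C)(C)[Si](C)(C)OS(=O)(=O)C(F)(F)F
Why: Silylation of the only free hydroxyl under buffered conditions that the acetate and the TES ether tolerate.

Step 18
Reactants: 29 O5 silyl ether, O8 acetate
Product: 30 C8 propargylic alcohol (5S,8R,9R,18Z,23R; 3,5-bis-OTBS; 9-OPMB; 23-OTES)
Conditions: K2CO3, MeOH, 0 °C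
Reagents that add atoms: none
Why: Mild methanolysis of the acetate frees O8 alone; the silyl ethers and the PMB ether are stable under these conditions.

Step 19
Reactants: 30 C8 propargylic alcohol
Product: 31 (6Z)-allylic alcohol (5S,6Z,8R,9R,18Z,23R)
Conditions: H2 (1 atm), Pd/CaCO3 poisoned with Pb(OAc)2 (Lindlar catalyst), quinoline, EtOAc, rt
Reagents that add atoms: none
Why: Lindlar semihydrogenation adds hydrogen syn to the alkyne to give the cis-olefin; the isolated C18=C19 olefin and the benzylic ether are not reduced by the poisoned catalyst.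

Step 20
Reactants: 31 (6Z)-allylic alcohol
Product: 32 epoxy alcohol (5S,6R,7R,8S,9R,18Z,23R; same spatial arrangement at C5–C9 as in 41; 8-OH free)
Conditions: VO(acac)2 (10 mol%), t-BuOOH (decane), CH2Cl2, 0 °C → rt
Reagents that add atoms: tert-butyl hydroperoxide, CC(C)(C)OO
Why: Hydroxyl-directed epoxidation: the vanadium alkoxide of O8 delivers the peroxide oxygen to the olefin face syn to O8 in the conformer with C8–H in the olefin plane (allylic 1,3-strain), giving the threo epoxy alcohol. The C5 silyloxy group lies on the opposite face in the same conformer, so both effects point the same way, and C18=C19 has no directing group and stays intact.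

Step 21
Reactants: 32 epoxy alcohol
Product: 33 O8 tert-butyldimethylsilyl ether (5S,6R,7S,8S,9R,18Z,23R; descriptor at C7 changes by priority only)
Conditions: t-BuMe2SiOTf, 2,6-lutidine, CH2Cl2, −78 → 0 °C
Reagents that add atoms: tert-butyldimethylsilyl trifluoromethanesulfonate, CC(C)(C)[Si](C)(C)OS(=O)(=O)C(F)(F)F
Why: The silyl triflate is needed for the hindered C8 hydroxyl; excess lutidine at low temperature keeps the oxirane from Lewis-acid opening.

Step 22
Reactants: 33 fully protected epoxide
Product: 34 C23 alcohol (5S,6R,7S,8S,9R,18Z,23R; 3,5,8-tris-OTBS; 9-OPMB)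
Conditions: pyridinium p-toluenesulfonate (cat.), MeOH/CH2Cl2, 0 °C
Reagents that add atoms: none
Why: Selective acid-catalysed methanolysis: a secondary TES ether is cleaved faster than a primary TBS ether and much faster than hindered secondary TBS ethers.

Step 23
Reactants: 34 C23 alcohol; 35 bis(2,2,2-trifluoroethyl)phosphonoacetic acid
Product: 36 C23 bis(2,2,2-trifluoroethyl)phosphonoacetate
Conditions: DCC, DMAP (cat.), CH2Cl2, 0 °C → rt
Reagents that add atoms: none
Why: Steglich esterification of the only free hydroxyl with retention at C23.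

Step 24
Reactants: 36 C23 phosphonoacetate
Product: 37 C3 primary alcohol
Conditions: HF·pyridine, pyridine, THF, 0 °C
Reagents that add atoms: none
Why: Buffered HF·pyridine removes a primary TBS ether in the presence of hindered secondary TBS ethers; the phosphonoacetate, the PMB ether and the oxirane tolerate it.

Step 25
Reactants: 37 C3 primary alcohol
Product: 38 C3 aldehyde
Conditions: Dess–Martin periodinane, NaHCO3, CH2Cl2, 0 °C; used crude
Reagents that add atoms: none
Why: Neutral oxidation to the β-silyloxy aldehyde without base that would cause elimination or premature olefination.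

Step 26
Reactants: 38 C3 aldehyde
Product: 39 macrolactone (2Z,18Z; 5,8-bis-OTBS; 9-OPMB)
Conditions: K2CO3, 18-crown-6, toluene (1 mM, slow addition of 38), 0 °C → rt
Reagents that add atoms: none
Why: Intramolecular Still–Gennari variant of the Horner–Wadsworth–Emmons reaction: the electron-poor trifluoroethyl phosphonate eliminates fast from the kinetic adduct and gives the Z-enoate while closing the 24-membered ring; high dilution suppresses oligomers.

Step 27
Reactants: 39 macrolactone
Product: 40 C9 alcohol (5,8-bis-OTBS macrolactone)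
Conditions: DDQ, CH2Cl2/pH 7 phosphate buffer, 0 °C
Reagents that add atoms: none
Why: Oxidative PMB cleavage under buffered conditions leaves the enoate, both olefins, the oxirane and the silyl ethers untouched.

Step 28
Reactants: 40 C9 alcohol
Product: 41 AKML B
Conditions: HF·pyridine, pyridine, THF, 0 °C → rt
Reagents that add atoms: none
Why: Buffered fluoride desilylation frees O5 and O8 without base (no Payne migration, no lactone opening) and without acid strong enough to open the oxirane.

## Compound list

1 | (R)-propylene oxide | C[C@@H]1CO1 | starting material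
2 | but-3-enylmagnesium bromide | C=CCC[Mg]Br | starting material
3 | (R)-hept-6-en-2-ol | C[C@@H](O)CCCC=C | intermediate
4 | (R)-triethyl(hept-6-en-2-yloxy)silane | C[C@@H](O[Si](CC)(CC)CC)CCCC=C | intermediate
5 | 3-[(4R)-4-(triethylsilyloxy)pentyl]-1,2,4-trioxolane (ozonide) | C[C@@H](O[Si](CC)(CC)CC)CCCC1OCOO1 | intermediate
6 | (R)-5-(triethylsilyloxy)hexanal | C[C@@H](O[Si](CC)(CC)CC)CCCC=O | intermediate
7 | 8-bromooctan-1-ol | OCCCCCCCCBr | starting material
8 | (8-hydroxyoctyl)triphenylphosphonium bromide | OCCCCCCCC[P+](c1ccccc1)(c1ccccc1)c1ccccc1.[Br-] | intermediate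
9 | sodium 8-(triphenylphosphoranylidene)octan-1-olate (alkoxide ylide) | [Na+].[O-]CCCCCCCC=P(c1ccccc1)(c1ccccc1)c1ccccc1 | intermediate
10 | (8Z,13R)-13-(triethylsilyloxy)tetradec-8-en-1-ol | C[C@@H](O[Si](CC)(CC)CC)CCC/C=C\CCCCCCCO | intermediate
11 | (2R,6Z)-14-bromo-2-(triethylsilyloxy)tetradec-6-ene | C[C@@H](O[Si](CC)(CC)CC)CCC/C=C\CCCCCCCBr | intermediate
12 | (S)-glycidol | OC[C@H]1CO1 | starting material
13 | (R)-2-[(4-methoxybenzyloxy)methyl]oxirane | COc1ccc(COC[C@H]2CO2)cc1 | intermediate
14 | [(8Z,13R)-13-(triethylsilyloxy)tetradec-8-enyl]magnesium bromide | C[C@@H](O[Si](CC)(CC)CC)CCC/C=C\CCCCCCC[Mg]Br | intermediate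
15 | (2R,11Z,16R)-1-(4-methoxybenzyloxy)-16-(triethylsilyloxy)heptadec-11-en-2-ol | C[C@@H](O[Si](CC)(CC)CC)CCC/C=C\CCCCCCCC[C@@H](O)COCc1ccc(OC)cc1 | intermediate
16 | (4R)-2-(4-methoxyphenyl)-4-[(9Z,14R)-14-(triethylsilyloxy)pentadec-9-enyl]-1,3-dioxolane | C[C@@H](O[Si](CC)(CC)CC)CCC/C=C\CCCCCCCC[C@@H]1COC(c2ccc(OC)cc2)O1 | intermediate
17 | (2R,11Z,16R)-2-(4-methoxybenzyloxy)-16-(triethylsilyloxy)heptadec-11-en-1-ol | C[C@@H](O[Si](CC)(CC)CC)CCC/C=C\CCCCCCCC[C@@H](OCc1ccc(OC)cc1)CO | intermediate
18 | (2R,11Z,16R)-2-(4-methoxybenzyloxy)-16-(triethylsilyloxy)heptadec-11-enal | C[C@@H](O[Si](CC)(CC)CC)CCC/C=C\CCCCCCCC[C@@H](OCc1ccc(OC)cc1)C=O | intermediate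
19 | methyl 3-hydroxypropanoate | COC(=O)CCO | starting material
20 | methyl 3-(tert-butyldimethylsilyloxy)propanoate | COC(=O)CCO[Si](C)(C)C(C)(C)C | intermediate
21 | 3-(tert-butyldimethylsilyloxy)-N-methoxy-N-methylpropanamide | CON(C)C(=O)CCO[Si](C)(C)C(C)(C)C | intermediate
22 | ethynylmagnesium bromide | C#C[Mg]Br | starting material
23 | bromomagnesium alkoxide of the (8R,9R)-C6–C24 ethynyl carbinol | C[C@@H](O[Si](CC)(CC)CC)CCC/C=C\CCCCCCCC[C@@H](OCc1ccc(OC)cc1)[C@H](O[Mg]Br)C#C | intermediate
24 | C6-bromomagnesio acetylide of alkoxide 23 | C[C@@H](O[Si](CC)(CC)CC)CCC/C=C\CCCCCCCC[C@@H](OCc1ccc(OC)cc1)[C@H](O[Mg]Br)C#C[Mg]Br | intermediate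
25 | C5 N-methoxy-N-methyl hemiaminal bis(bromomagnesium) alkoxide | C[C@@H](O[Si](CC)(CC)CC)CCC/C=C\CCCCCCCC[C@@H](OCc1ccc(OC)cc1)[C@H](O[Mg]Br)C#CC(O[Mg]Br)(CCO[Si](C)(C)C(C)(C)C)N(C)OC | intermediate
26 | C3–C24 hydroxy ynone (8R,9R,18Z,23R): 3-OTBS, 5-oxo, 6-yne, 8-OH, 9-OPMB, 23-OTES | C[C@@H](O[Si](CC)(CC)CC)CCC/C=C\CCCCCCCC[C@@H](OCc1ccc(OC)cc1)[C@H](O)C#CC(=O)CCO[Si](C)(C)C(C)(C)C | intermediate
27 | O8 acetate of 26 (8R,9R,18Z,23R) | C[C@@H](O[Si](CC)(CC)CC)CCC/C=C\CCCCCCCC[C@@H](OCc1ccc(OC)cc1)[C@H](OC(C)=O)C#CC(=O)CCO[Si](C)(C)C(C)(C)C | intermediate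
28 | C5 propargylic alcohol (5S,8R,9R,18Z,23R): 3-OTBS, 5-OH, 8-OAc, 9-OPMB, 23-OTES | C[C@@H](O[Si](CC)(CC)CC)CCC/C=C\CCCCCCCC[C@@H](OCc1ccc(OC)cc1)[C@H](OC(C)=O)C#C[C@@H](O)CCO[Si](C)(C)C(C)(C)C | intermediate
29 | O5 TBS ether of 28 (5S,8R,9R,18Z,23R) | C[C@@H](O[Si](CC)(CC)CC)CCC/C=C\CCCCCCCC[C@@H](OCc1ccc(OC)cc1)[C@H](OC(C)=O)C#C[C@@H](O[Si](C)(C)C(C)(C)C)CCO[Si](C)(C)C(C)(C)C | intermediate
30 | C8 propargylic alcohol (5S,8R,9R,18Z,23R): 3,5-bis-OTBS, 8-OH, 9-OPMB, 23-OTES | C[C@@H](O[Si](CC)(CC)CC)CCC/C=C\CCCCCCCC[C@@H](OCc1ccc(OC)cc1)[C@H](O)C#C[C@@H](O[Si](C)(C)C(C)(C)C)CCO[Si](C)(C)C(C)(C)C | intermediate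
31 | (6Z)-allylic alcohol (5S,6Z,8R,9R,18Z,23R) | C[C@@H](O[Si](CC)(CC)CC)CCC/C=C\CCCCCCCC[C@@H](OCc1ccc(OC)cc1)[C@H](O)/C=C\[C@@H](O[Si](C)(C)C(C)(C)C)CCO[Si](C)(C)C(C)(C)C | intermediate
32 | 6,7-cis-epoxy alcohol (5S,6R,7R,8S,9R,18Z,23R): 8-OH free | C[C@@H](O[Si](CC)(CC)CC)CCC/C=C\CCCCCCCC[C@@H](OCc1ccc(OC)cc1)[C@H](O)[C@H]2O[C@H]2[C@@H](O[Si](C)(C)C(C)(C)C)CCO[Si](C)(C)C(C)(C)C | intermediate
33 | fully protected epoxide (5S,6R,7S,8S,9R,18Z,23R): 3,5,8-tris-OTBS, 9-OPMB, 23-OTES | C[C@@H](O[Si](CC)(CC)CC)CCC/C=C\CCCCCCCC[C@@H](OCc1ccc(OC)cc1)[C@H](O[Si](C)(C)C(C)(C)C)[C@H]2O[C@H]2[C@@H](O[Si](C)(C)C(C)(C)C)CCO[Si](C)(C)C(C)(C)C | intermediate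
34 | C23 alcohol (5S,6R,7S,8S,9R,18Z,23R): 3,5,8-tris-OTBS, 9-OPMB | C[C@@H](O)CCC/C=C\CCCCCCCC[C@@H](OCc1ccc(OC)cc1)[C@H](O[Si](C)(C)C(C)(C)C)[C@H]2O[C@H]2[C@@H](O[Si](C)(C)C(C)(C)C)CCO[Si](C)(C)C(C)(C)C | intermediate
35 | bis(2,2,2-trifluoroethyl)phosphonoacetic acid | OC(=O)CP(=O)(OCC(F)(F)F)OCC(F)(F)F | starting material
36 | C23 bis(2,2,2-trifluoroethyl)phosphonoacetate of 34 | C[C@@H](OC(=O)CP(=O)(OCC(F)(F)F)OCC(F)(F)F)CCC/C=C\CCCCCCCC[C@@H](OCc1ccc(OC)cc1)[C@H](O[Si](C)(C)C(C)(C)C)[C@H]2O[C@H]2[C@@H](O[Si](C)(C)C(C)(C)C)CCO[Si](C)(C)C(C)(C)C | intermediate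
37 | C3 primary alcohol: 5,8-bis-OTBS, 9-OPMB, 23-phosphonoacetate | C[C@@H](OC(=O)CP(=O)(OCC(F)(F)F)OCC(F)(F)F)CCC/C=C\CCCCCCCC[C@@H](OCc1ccc(OC)cc1)[C@H](O[Si](C)(C)C(C)(C)C)[C@H]2O[C@H]2[C@@H](O[Si](C)(C)C(C)(C)C)CCO | intermediate
38 | C3 aldehyde: 5,8-bis-OTBS, 9-OPMB, 23-phosphonoacetate | C[C@@H](OC(=O)CP(=O)(OCC(F)(F)F)OCC(F)(F)F)CCC/C=C\CCCCCCCC[C@@H](OCc1ccc(OC)cc1)[C@H](O[Si](C)(C)C(C)(C)C)[C@H]2O[C@H]2[C@@H](O[Si](C)(C)C(C)(C)C)CC=O | intermediate
39 | macrolactone (2Z,18Z): 5,8-bis-OTBS, 9-OPMB, stereocentres as in 41 | C[C@@H]1CCC/C=C\CCCCCCCC[C@@H](OCc2ccc(OC)cc2)[C@H](O[Si](C)(C)C(C)(C)C)[C@H]3O[C@H]3[C@@H](O[Si](C)(C)C(C)(C)C)C/C=C\C(=O)O1 | intermediate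
40 | macrolactone (2Z,18Z): 5,8-bis-OTBS, 9-OH | C[C@@H]1CCC/C=C\CCCCCCCC[C@@H](O)[C@H](O[Si](C)(C)C(C)(C)C)[C@H]2O[C@H]2[C@@H](O[Si](C)(C)C(C)(C)C)C/C=C\C(=O)O1 | intermediate
41 | AKML B (2Z,5S,6S,7R,8S,9R,18Z,23R) | C[C@@H]1CCC/C=C\CCCCCCCC[C@@H](O)[C@H](O)[C@H]2O[C@H]2[C@@H](O)C/C=C\C(=O)O1 | target

## Step count and risks

Total: 28 steps. Longest linear sequence: 24 steps from (R)-propylene oxide (steps 1–3, 5, 6, 8–11, 14–28). Steps 4, 7, 12 and 13 are side branches.

**Step 14 (key step).** The most likely failure is loss of face selectivity at C8: the THF that comes with the two Grignard reagents competes with the O9 ether for magnesium, so part of the addition goes through an open transition state and gives the 8-epimer. Incomplete C-metalation of 23 and amine addition to the ynone on quench are secondary concerns. The fallback sets out from 18 and comes back at 26, with C8 set by a catalyst instead of the chelate: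
- LiC≡CSiMe3 is added to 18 without regard to selectivity, giving the epimeric trimethylsilyl alkynols F1.
- Dess–Martin oxidation gives the ynone F2.
- Transfer hydrogenation with the same (S,S) ruthenium catalyst as in step 16 gives the (8R)-alkynol F3.
- K2CO3/MeOH removes the C-silyl group to give the terminal alkynol F4.
- F4 is doubly metalated with EtMgBr (2.2 equiv), which gives 24, and acylated with 21 to give 26.

**Step 10.** Reductive opening of a five-membered acetal is less regioselective than that of six-membered acetals. Hydride delivery after cleavage of the wrong C–O bond returns the PMB group to O8 and regenerates 15, which can be recycled through step 9. The fallback sets out from 15 and comes back at 17: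
- DDQ in wet CH2Cl2 removes the PMB group to give the 1,2-diol F5.
- Pivaloyl chloride/pyridine acylates the primary hydroxyl to give F6.
- 4-Methoxybenzyl trichloroacetimidate with La(OTf)3 (cat.) puts PMB on O9 to give F7.
- iBu2AlH at −78 °C removes the pivalate to give 17.

**Step 20.** The risk is insufficient face selectivity. Vanadium-directed epoxidation of simple cis-allylic alcohols is only moderately threo-selective, so the outcome depends on the extra bulk at C5 and C9; oxidation of the allylic alcohol to the enone may compete. The fallback sets out from 31 and comes back at 32 and changes the source of control from substrate to catalyst: VO(OiPr)3 with a C2-symmetric chiral bis-hydroxamic acid ligand and t-BuOOH, using the ligand enantiomer that matches the O8 face. No new compound is made.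

**Step 22.** A secondary TES ether and a primary TBS ether differ only modestly in acid lability, so the primary TBS ether may be lost at the same time, and long exposure risks acid opening of the oxirane. The fallback sets out from 33 and comes back at 34, and replaces the selective deprotection by a selective protection: HF·pyridine removes both groups to give the 3,23-diol F8, and t-BuMe2SiCl/imidazole at −20 °C silylates only the primary hydroxyl.

**Step 26.** Oligomerisation, loss of Z-selectivity in the ring-forming elimination, or base-induced β-elimination of the C5 silyloxy group from the aldehyde may occur. The fallback sets out from 34 and comes back at 39, making the Z-enoate intermolecularly and closing the ring at the ester: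
- HF·pyridine gives the diol F8 (the same diol as under step 22).
- TEMPO/PhI(OAc)2 oxidises only the primary hydroxyl to give the hydroxy aldehyde F9.
- Still–Gennari olefination with methyl bis(2,2,2-trifluoroethyl)phosphonoacetate, KN(SiMe3)2 and 18-crown-6 at −78 °C gives the hydroxy Z-enoate F10.
- LiOH in aqueous THF at 0 °C gives the seco acid F11.
- Shiina macrolactonisation (2-methyl-6-nitrobenzoic anhydride, DMAP, toluene, high dilution, rt) gives 39.

## Further compounds

F1 | step 14 | C6–C24 trimethylsilyl alkynol, both C8 epimers (9R,18Z,23R) | C[C@@H](O[Si](CC)(CC)CC)CCC/C=C\CCCCCCCC[C@@H](OCc1ccc(OC)cc1)C(O)C#C[Si](C)(C)C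
F2 | step 14 | C8 trimethylsilyl ynone (9R,18Z,23R) | C[C@@H](O[Si](CC)(CC)CC)CCC/C=C\CCCCCCCC[C@@H](OCc1ccc(OC)cc1)C(=O)C#C[Si](C)(C)C
F3 | step 14 | (8R,9R,18Z,23R) trimethylsilyl alkynol | C[C@@H](O[Si](CC)(CC)CC)CCC/C=C\CCCCCCCC[C@@H](OCc1ccc(OC)cc1)[C@H](O)C#C[Si](C)(C)C
F4 | step 14 | (8R,9R,18Z,23R) terminal alkynol | C[C@@H](O[Si](CC)(CC)CC)CCC/C=C\CCCCCCCC[C@@H](OCc1ccc(OC)cc1)[C@H](O)C#C
F5 | step 10 | (2R,11Z,16R)-16-(triethylsilyloxy)heptadec-11-ene-1,2-diol | C[C@@H](O[Si](CC)(CC)CC)CCC/C=C\CCCCCCCC[C@@H](O)CO
F6 | step 10 | (2R,11Z,16R)-2-hydroxy-16-(triethylsilyloxy)heptadec-11-enyl pivalate | C[C@@H](O[Si](CC)(CC)CC)CCC/C=C\CCCCCCCC[C@@H](O)COC(=O)C(C)(C)C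
F7 | step 10 | (2R,11Z,16R)-2-(4-methoxybenzyloxy)-16-(triethylsilyloxy)heptadec-11-enyl pivalate | C[C@@H](O[Si](CC)(CC)CC)CCC/C=C\CCCCCCCC[C@@H](OCc1ccc(OC)cc1)COC(=O)C(C)(C)C
F0 | step 20 | none | none
F8 | step 22 | 3,23-diol: 5,8-bis-OTBS, 9-OPMB epoxide | C[C@@H](O)CCC/C=C\CCCCCCCC[C@@H](OCc1ccc(OC)cc1)[C@H](O[Si](C)(C)C(C)(C)C)[C@H]2O[C@H]2[C@@H](O[Si](C)(C)C(C)(C)C)CCO
F9 | step 26 | 23-hydroxy C3 aldehyde: 5,8-bis-OTBS, 9-OPMB | C[C@@H](O)CCC/C=C\CCCCCCCC[C@@H](OCc1ccc(OC)cc1)[C@H](O[Si](C)(C)C(C)(C)C)[C@H]2O[C@H]2[C@@H](O[Si](C)(C)C(C)(C)C)CC=O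
F10 | step 26 | methyl (2Z)-23-hydroxy enoate: 5,8-bis-OTBS, 9-OPMB | C[C@@H](O)CCC/C=C\CCCCCCCC[C@@H](OCc1ccc(OC)cc1)[C@H](O[Si](C)(C)C(C)(C)C)[C@H]2O[C@H]2[C@@H](O[Si](C)(C)C(C)(C)C)C/C=C\C(=O)OC
F11 | step 26 | (2Z)-23-hydroxy seco acid: 5,8-bis-OTBS, 9-OPMB | C[C@@H](O)CCC/C=C\CCCCCCCC[C@@H](OCc1ccc(OC)cc1)[C@H](O[Si](C)(C)C(C)(C)C)[C@H]2O[C@H]2[C@@H](O[Si](C)(C)C(C)(C)C)C/C=C\C(=O)O
A1 | alternative 1 | C3 aldehyde with C23 bis(2,2,2-trifluoroethyl)phosphonoacetate and 5,8,9-tris(triethylsilyl) ethers | C[C@@H](OC(=O)CP(=O)(OCC(F)(F)F)OCC(F)(F)F)CCC/C=C\CCCCCCCC[C@@H](O[Si](CC)(CC)CC)[C@H](O[Si](CC)(CC)CC)[C@H]1O[C@H]1[C@@H](O[Si](CC)(CC)CC)CC=O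
A2 | alternative 1 | tris(triethylsilyl) ether of the target macrolide | C[C@@H]1CCC/C=C\CCCCCCCC[C@@H](O[Si](CC)(CC)CC)[C@H](O[Si](CC)(CC)CC)[C@H]2O[C@H]2[C@@H](O[Si](CC)(CC)CC)C/C=C\C(=O)O1
A3 | alternative 2 | 24-membered (2Z,6Z,18Z)-triene lactone with free C8 hydroxyl, O5 TBS and O9 PMB | C[C@@H]1CCC/C=C\CCCCCCCC[C@@H](OCc2ccc(OC)cc2)[C@H](O)/C=C\[C@@H](O[Si](C)(C)C(C)(C)C)C/C=C\C(=O)O1
A4 | alternative 2 | target with O9 PMB and O5 TBS ethers | C[C@@H]1CCC/C=C\CCCCCCCC[C@@H](OCc2ccc(OC)cc2)[C@H](O)[C@H]3O[C@H]3[C@@H](O[Si](C)(C)C(C)(C)C)C/C=C\C(=O)O1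
A5 | alternative 3 | O5–Si–O8 diisopropylsilyl bis-allyl ether (acyclic diene) | C[C@@H](O[Si](C)(C)C(C)(C)C)CCC/C=C\CCCCCCCC[C@@H](OCc1ccc(OC)cc1)[C@@H](C=C)O[Si](C(C)C)(C(C)C)O[C@@H](CC(=O)OC)C=C
A6 | alternative 3 | seven-membered cyclic silaketal with cis C6=C7 | C[C@@H](O[Si](C)(C)C(C)(C)C)CCC/C=C\CCCCCCCC[C@@H](OCc1ccc(OC)cc1)[C@@H]2O[Si](C(C)C)(C(C)C)O[C@@H](CC(=O)OC)C=C2
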